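## Retrosynthetic overview
1. The C1 enone comes from a C1 allylic alcohol. The ten-membered ring is closed last at C1–C10 by a Nozaki–Hiyama–Kishi reaction of a 2-bromoalkene with an aldehyde, and that aldehyde is masked until then as the prenyl alkene of geraniol.
2. C8–C9 is made by reagent-controlled 2-bromoallylboration of a β-formylbutenolide, followed by tiglate formation.
3. The C7=C11 butenolide with C13–OAc comes from a saturated trans-γ-lactone by Claisen formylation, selenenylation, reduction, acetylation and selenoxide elimination.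
4. The key bond is C6–C7. It is formed by an intermolecular Evans syn-aldol of a crotonyl imide boron dienolate with the epoxy aldehyde obtained from geraniol by Sharpless epoxidation.
5. Order of ring formation: epoxide, then γ-lactone, then butenolide, then the ten-membered carbocycle.

Assumption: locants C1–C15 follow germacranolide numbering (C1 ketone, C4/C5 epoxide, C6 lactone CH–O, C7=C11 butenolide alkene, C8 CH–O-tiglate, C10=C14 exocyclic methylene, C12 lactone C=O, C13 CH2OAc, C15 methyl). The target is (4R,5R,6S,8S).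

## Route

Step 1
Reactants: 1 geraniol
Product: 2 (2R,3R)-2,3-epoxygeraniol
Conditions: Ti(OiPr)4 (5 mol %), D-(−)-diethyl tartrate (6 mol %), t-BuOOH, 4 Å MS, CH2Cl2, −20 °C
Reagents that add atoms: tert-butyl hydroperoxide, CC(C)(C)OO
Why: In this Katsuki–Sharpless asymmetric epoxidation only the allylic-alcohol alkene binds to titanium, and D-(−)-tartrate gives the mirror image of the well-known (2S,3S) product of L-(+)-tartrate, which sets C4 (R) and C5 (R) from the E-alkene.

Step 2
Reactants: 2 (2R,3R)-2,3-epoxygeraniol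
Product: 3 (2S,3R)-epoxygeranial
Conditions: TEMPO (2,2,6,6-tetramethylpiperidin-1-oxyl, 10 mol %), PhI(OAc)2, CH2Cl2, rt
Reagents that add atoms: none
Why: This oxoammonium (TEMPO) oxidation stops at the aldehyde, spares the epoxide and the prenyl alkene, and leaves the geometry untouched, so the C5 descriptor changes only because CHO outranks C4.

Step 3
Reactants: 4 (S)-4-benzyloxazolidin-2-one; 5 (E)-but-2-enoyl chloride
Product: 7 (S)-4-benzyl-3-[(E)-but-2-enoyl]oxazolidin-2-one, via N-lithio oxazolidinone 6 (not isolated)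
Conditions: n-BuLi, THF, −78 °C; then 5, −78 → 0 °C
Reagents that add atoms: none
Why: This is a standard N-acylation of the lithiated Evans auxiliary by an acid chloride, and no stereocentre is formed.

Step 4 (key C6–C7 bond)
Reactants: 7 (S)-4-benzyl-3-[(E)-but-2-enoyl]oxazolidin-2-one; 3 (2S,3R)-epoxygeranial
Product: 10 syn-aldol imide (6S,7S), via boron dienolate 8 (not isolated), via boron aldolate 9 (not isolated)
Conditions: Bu2BOTf, Et3N, CH2Cl2, −78 → 0 °C; 3, −78 → 0 °C; pH 7 buffer, MeOH, 30 % H2O2, 0 °C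
Reagents that add atoms: none
Why: In this intermolecular Evans boron aldol, γ-deprotonation gives the Z-dienolate, which reacts at its α-carbon through a Zimmerman–Traxler chair, and the (S)-benzyl auxiliary sets C6 (S) and C7 (S) in the same sense as benzaldehyde gives the (2S,3S) adduct, so it overrides the aldehyde bias and turns the minor enantiomer of 3 into a separable diastereomer.

Step 5
Reactants: 10 syn-aldol imide (6S,7S)
Product: 11 2-vinyl-1,3-diol (6S,7R)
Conditions: LiBH4, Et2O, H2O (1 equiv), 0 °C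
Reagents that add atoms: none
Why: In this reductive auxiliary cleavage the activated imide carbonyl is reduced much faster than the epoxide is opened, and C7 changes descriptor only through ligand priorities.

Step 6
Reactants: 11 2-vinyl-1,3-diol (6S,7R)
Product: 12 C8 primary TBS ether
Conditions: TBSCl (1.05 equiv), imidazole, CH2Cl2, 0 °C
Reagents that add atoms: tert-butyldimethylsilyl chloride, CC(C)(C)[Si](C)(C)Cl
Why: This silylation is selective on steric grounds for the primary C8 hydroxyl over the secondary C6 hydroxyl.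

Step 7
Reactants: 12 C8 primary TBS ether
Product: 14 C6/C12 1,4-diol, via bis(9-BBN) adduct 13 (not isolated)
Conditions: 9-BBN (2.5 equiv), THF, 0 °C → rt; NaBO3·4H2O, THF/H2O, rt
Reagents that add atoms: sodium perborate, [Na+].[Na+].O[B-]1(O)OO[B-](O)(O)OO1
Why: In this Brown hydroboration–oxidation, bulky 9-BBN adds anti-Markovnikov to the monosubstituted vinyl group far faster than to the trisubstituted prenyl alkene, and mild perborate avoids Payne rearrangement of the epoxy alcohol.

Step 8
Reactants: 14 C6/C12 1,4-diol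
Product: 16 trans-γ-lactone (6S,7R), via lactol 15 (not isolated)
Conditions: TEMPO (20 mol %), PhI(OAc)2 (2.5 equiv), CH2Cl2, rt
Reagents that add atoms: none
Why: In this TEMPO oxidative lactonisation the primary alcohol is oxidised selectively, the C6 hydroxyl closes the lactol, and a second oxidation gives the lactone, with C5 and C8 trans as dictated by the syn-aldol.

Step 9
Reactants: 16 trans-γ-lactone (6S,7R)
Product: 18 α-formyl lactone (enol/aldehyde tautomers), via lithium enolate 17 (not isolated)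
Conditions: LiN(iPr)2 (1.15 equiv), THF, −78 °C; HCO2Et (5 equiv), −78 → 0 °C; AcOH quench
Reagents that add atoms: ethyl formate, CCOC=O
Why: This crossed Claisen condensation (formylation) at the only enolisable position, C11, brings in C13 and is driven by formation of the stabilised β-dicarbonyl enolate.

Step 10
Reactants: 18 α-formyl lactone
Product: 19 α-formyl-α-phenylselanyl lactone (11R)
Conditions: PhSeCl (1.05 equiv), pyridine, CH2Cl2, 0 °C, 15 min
Reagents that add atoms: benzeneselenenyl chloride, Cl[Se]c1ccccc1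
Why: In this electrophilic selenenylation of the β-dicarbonyl enol, selenium enters anti to the neighbouring C7 CH2OTBS group and therefore cis to H-7, and the enol outcompetes the reversible addition of PhSeCl to the prenyl alkene.

Step 11
Reactants: 19 α-formyl-α-phenylselanyl lactone
Product: 20 α-(hydroxymethyl) selenide
Conditions: NaBH4, CeCl3·7H2O, MeOH, −78 °C
Reagents that add atoms: none
Why: This chemoselective Luche-type 1,2-reduction of the aldehyde at low temperature is faster than deformylation and leaves the lactone, selenide and epoxide intact.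

Step 12
Reactants: 20 α-(hydroxymethyl) selenide
Product: 21 α-(acetoxymethyl) selenide
Conditions: Ac2O, pyridine, 4-(dimethylamino)pyridine (cat.), CH2Cl2, 0 °C
Reagents that add atoms: acetic anhydride, CC(=O)OC(C)=O
Why: This simple O-acetylation of the primary alcohol installs the C13 acetate of the target before the alkene is made.

Step 13
Reactants: 21 α-(acetoxymethyl) selenide
Product: 23 butenolide acetate with C8 OTBS, via selenoxide 22 (not isolated)
Conditions: 30 % H2O2, pyridine, CH2Cl2, 0 °C → rt, 30 min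
Reagents that add atoms: none
Why: In this selenoxide syn-elimination, elimination avoids the oxygen-bearing C13 and takes the cis H-7, which gives the tetrasubstituted C7=C11 alkene under non-basic conditions, erases C7 and C11, and leaves C6 untouched.

Step 14
Reactants: 23 butenolide acetate with C8 OTBS
Product: 24 C8 primary allylic alcohol
Conditions: HF·pyridine, excess pyridine, THF, 0 °C
Reagents that add atoms: none
Why: This buffered fluoride desilylation avoids base, so there is no deprotonation at C6 or acetate migration, and it is mild enough for a trisubstituted epoxide.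

Step 15
Reactants: 24 C8 primary allylic alcohol
Product: 25 β-formylbutenolide
Conditions: Dess–Martin periodinane, 2,6-lutidine, CH2Cl2, 0 °C
Reagents that add atoms: none
Why: Dess–Martin oxidation of the allylic alcohol under buffered, non-basic conditions keeps the C6 stereocentre and the epoxide intact.

Step 16
Reactants: 26 2,3-dibromopropene; 27 tributylstannane
Product: 29 (2-bromoallyl)tributylstannane, via tributylstannyllithium 28 (not isolated)
Conditions: LiN(iPr)2, THF, 0 °C; added to 26 (excess), THF, −78 °C → rt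
Reagents that add atoms: none
Why: The stannyl anion displaces only the allylic bromide (SN2), while the vinylic bromide is inert.

Step 17
Reactants: 25 β-formylbutenolide; 29 (2-bromoallyl)tributylstannane
Product: 31 (8S)-2-bromohomoallylic alcohol, via B-(2-bromoallyl)diazaborolidine 30 (not isolated)
Conditions: (S,S)-TsNHCH(Ph)CH(Ph)NHTs, BBr3, CH2Cl2, 0 °C → rt, evaporate; 29 (slight excess), CH2Cl2, rt; 25, −78 °C; pH 7 buffer
Reagents that add atoms: none
Why: In this Corey enantioselective carbonyl allylation, tin-to-boron exchange gives a chiral 2-bromoallylborane that adds through a closed chair, and the (S,S)-controller is taken to give the S carbinol, which rests on a steric transition-state model and recalled precedent for benzaldehyde and enals and is to be confirmed by Mosher ester analysis, setting C8 (S) under neutral conditions at −78 °C.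

Step 18
Reactants: 31 (8S)-2-bromohomoallylic alcohol; 32 tigloyl chloride
Product: 33 (8S)-tiglate
Conditions: pyridine, 4-(dimethylamino)pyridine (cat.), CH2Cl2, 0 °C → rt
Reagents that add atoms: none
Why: This O-acylation proceeds with retention at C8, the E-configured tiglate is the stable geometry, and weak bases spare H-6.

Step 19
Reactants: 33 (8S)-tiglate
Product: 35 C1 aldehyde, via secondary ozonide 34 (not isolated)
Conditions: O3, CH2Cl2, −78 °C, Sudan Red 7B end point; Me2S, −78 °C → rt
Reagents that add atoms: ozone, [O-][O+]=O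
Why: In this chemoselective ozonolysis the electron-rich trisubstituted prenyl alkene reacts far faster than the bromoalkene, tiglate or butenolide alkenes, and the aldehyde appears without ever passing through a free C1 alcohol that could open the epoxide.

Step 20
Reactants: 35 C1 aldehyde
Product: 37 macrocyclic C1 allylic alcohol (C1 epimers), via alkenyl-CrCl2 species 36 (not isolated)
Conditions: CrCl2 (15 equiv), NiCl2 (0.15 equiv), degassed DMSO, 2 mM, slow addition, rt → 40 °C
Reagents that add atoms: none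
Why: In this intramolecular Nozaki–Hiyama–Kishi reaction, zerovalent nickel inserts into the C–Br bond and transmetallates to chromium, the alkenylchromium adds only to the aldehyde and tolerates the esters, lactone and epoxide, and the new C1 centre is removed in the next step.

Step 21
Reactants: 37 macrocyclic C1 allylic alcohol
Product: 38 target
Conditions: Dess–Martin periodinane, 2,6-lutidine, CH2Cl2, 0 °C; chromatography on pH 7-buffered silica
Reagents that add atoms: none
Why: Dess–Martin oxidation converts both C1 epimers to the single α-methylene ketone under neutral conditions that avoid transannular opening of the 4,5-epoxide.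

## Compound list
1 | geraniol | CC(C)=CCC/C(C)=C/CO | starting material
2 | [(2R,3R)-3-methyl-3-(4-methylpent-3-enyl)oxiran-2-yl]methanol | OC[C@H]1O[C@]1(C)CCC=C(C)C | intermediate
3 | (2S,3R)-3-methyl-3-(4-methylpent-3-enyl)oxirane-2-carbaldehyde | O=C[C@H]1O[C@]1(C)CCC=C(C)C | intermediate
4 | (S)-4-benzyl-1,3-oxazolidin-2-one | O=C1N[C@@H](Cc2ccccc2)CO1 | starting material
5 | (E)-but-2-enoyl chloride | C/C=C/C(=O)Cl | starting material
6 | N-lithio-(S)-4-benzyloxazolidin-2-one (not isolated) | [Li]N1[C@@H](Cc2ccccc2)COC1=O | intermediate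
7 | (S)-4-benzyl-3-[(E)-but-2-enoyl]oxazolidin-2-one | C/C=C/C(=O)N1[C@@H](Cc2ccccc2)COC1=O | intermediate
8 | dibutylboron (Z)-dienolate of 7 (not isolated) | C=C/C=C(\OB(CCCC)CCCC)N1[C@@H](Cc2ccccc2)COC1=O | intermediate
9 | dibutylboron aldolate of 10 (not isolated) | O=C(N1[C@@H](Cc2ccccc2)COC1=O)[C@@H](C=C)[C@H](OB(CCCC)CCCC)[C@H]1O[C@]1(C)CCC=C(C)C | intermediate
10 | (S)-4-benzyl-3-{(2S,3S)-2-ethenyl-3-hydroxy-3-[(2R,3R)-3-methyl-3-(4-methylpent-3-enyl)oxiran-2-yl]propanoyl}oxazolidin-2-one | O=C(N1[C@@H](Cc2ccccc2)COC1=O)[C@@H](C=C)[C@H](O)[C@H]1O[C@]1(C)CCC=C(C)C | intermediate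
11 | (1S,2R)-2-ethenyl-1-[(2R,3R)-3-methyl-3-(4-methylpent-3-enyl)oxiran-2-yl]propane-1,3-diol | OC[C@@H](C=C)[C@H](O)[C@H]1O[C@]1(C)CCC=C(C)C | intermediate
12 | (1S,2R)-2-[(TBS-oxy)methyl]-1-[(2R,3R)-3-methyl-3-(4-methylpent-3-enyl)oxiran-2-yl]but-3-en-1-ol | CC(C)(C)[Si](C)(C)OC[C@@H](C=C)[C@H](O)[C@H]1O[C@]1(C)CCC=C(C)C | intermediate
13 | C12-(9-BBN) borane / C6-O-(9-BBN) borinate of 12 (not isolated) | CC(C)(C)[Si](C)(C)OC[C@@H](CCB1C2CCCC1CCC2)[C@H](OB1C2CCCC1CCC2)[C@H]1O[C@]1(C)CCC=C(C)C | intermediate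
14 | (3R,4S)-3-[(TBS-oxy)methyl]-4-[(2R,3R)-3-methyl-3-(4-methylpent-3-enyl)oxiran-2-yl]butane-1,4-diol | CC(C)(C)[Si](C)(C)OC[C@@H](CCO)[C@H](O)[C@H]1O[C@]1(C)CCC=C(C)C | intermediate
15 | lactol of 16, anomers (not isolated) | OC1C[C@H](CO[Si](C)(C)C(C)(C)C)[C@H](O1)[C@H]2O[C@]2(C)CCC=C(C)C | intermediate
16 | (4R,5S)-4-[(TBS-oxy)methyl]-5-[(2R,3R)-3-methyl-3-(4-methylpent-3-enyl)oxiran-2-yl]dihydrofuran-2(3H)-one | O=C1C[C@H](CO[Si](C)(C)C(C)(C)C)[C@H](O1)[C@H]2O[C@]2(C)CCC=C(C)C | intermediate
17 | lithium enolate of 16 (not isolated) | [Li]OC1=C[C@H](CO[Si](C)(C)C(C)(C)C)[C@H](O1)[C@H]2O[C@]2(C)CCC=C(C)C | intermediate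
18 | (4R,5S)-3-formyl derivative of 16, C3 epimers in equilibrium with the hydroxymethylene enol | O=C1C(C=O)[C@H](CO[Si](C)(C)C(C)(C)C)[C@H](O1)[C@H]2O[C@]2(C)CCC=C(C)C | intermediate
19 | (3R,4R,5S)-3-formyl-3-(phenylselanyl) lactone, PhSe cis to H-4 | O=C1[C@@](C=O)([Se]c2ccccc2)[C@H](CO[Si](C)(C)C(C)(C)C)[C@H](O1)[C@H]2O[C@]2(C)CCC=C(C)C | intermediate
20 | (3R,4R,5S)-3-(hydroxymethyl)-3-(phenylselanyl) lactone | O=C1[C@@](CO)([Se]c2ccccc2)[C@H](CO[Si](C)(C)C(C)(C)C)[C@H](O1)[C@H]2O[C@]2(C)CCC=C(C)C | intermediate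
21 | (3R,4R,5S)-3-(acetoxymethyl)-3-(phenylselanyl) lactone | O=C1[C@@](COC(C)=O)([Se]c2ccccc2)[C@H](CO[Si](C)(C)C(C)(C)C)[C@H](O1)[C@H]2O[C@]2(C)CCC=C(C)C | intermediate
22 | selenoxide of 21 (not isolated) | O=C1[C@@](COC(C)=O)([Se](=O)c2ccccc2)[C@H](CO[Si](C)(C)C(C)(C)C)[C@H](O1)[C@H]2O[C@]2(C)CCC=C(C)C | intermediate
23 | {(5S)-4-[(TBS-oxy)methyl]-5-[(2R,3R)-3-methyl-3-(4-methylpent-3-enyl)oxiran-2-yl]-2-oxo-2,5-dihydrofuran-3-yl}methyl acetate | O=C1C(COC(C)=O)=C(CO[Si](C)(C)C(C)(C)C)[C@H](O1)[C@H]2O[C@]2(C)CCC=C(C)C | intermediate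
24 | 4-(hydroxymethyl) analogue of 23 | O=C1C(COC(C)=O)=C(CO)[C@H](O1)[C@H]2O[C@]2(C)CCC=C(C)C | intermediate
25 | 4-formyl analogue of 23 | O=C1C(COC(C)=O)=C(C=O)[C@H](O1)[C@H]2O[C@]2(C)CCC=C(C)C | intermediate
26 | 2,3-dibromoprop-1-ene | C=C(Br)CBr | starting material
27 | tributylstannane | CCCC[SnH](CCCC)CCCC | starting material
28 | tributylstannyllithium (not isolated) | [Li][Sn](CCCC)(CCCC)CCCC | intermediate
29 | (2-bromoprop-2-enyl)tributylstannane | C=C(Br)C[Sn](CCCC)(CCCC)CCCC | intermediate
30 | (4S,5S)-2-(2-bromoprop-2-enyl)-4,5-diphenyl-1,3-ditosyl-1,3,2-diazaborolidine (not isolated) | C=C(Br)CB1N(S(=O)(=O)c2ccc(C)cc2)[C@@H](c2ccccc2)[C@H](c2ccccc2)N1S(=O)(=O)c1ccc(C)cc1 | intermediate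
31 | {(5S)-4-[(1S)-3-bromo-1-hydroxybut-3-enyl]-5-[(2R,3R)-3-methyl-3-(4-methylpent-3-enyl)oxiran-2-yl]-2-oxo-2,5-dihydrofuran-3-yl}methyl acetate | O=C1C(COC(C)=O)=C([C@@H](O)CC(Br)=C)[C@H](O1)[C@H]2O[C@]2(C)CCC=C(C)C | intermediate
32 | (E)-2-methylbut-2-enoyl chloride (tigloyl chloride) | C/C=C(\C)C(=O)Cl | starting material
33 | (8S)-tiglate of 31 | O=C1C(COC(C)=O)=C([C@@H](OC(=O)/C(C)=C/C)CC(Br)=C)[C@H](O1)[C@H]2O[C@]2(C)CCC=C(C)C | intermediate
34 | 1,2,4-trioxolane from the prenyl alkene of 33 (not isolated) | O=C1C(COC(C)=O)=C([C@@H](OC(=O)/C(C)=C/C)CC(Br)=C)[C@H](O1)[C@H]2O[C@]2(C)CCC3OOC(C)(C)O3 | intermediate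
35 | C1 aldehyde (3-oxopropyl on the oxirane) | O=C1C(COC(C)=O)=C([C@@H](OC(=O)/C(C)=C/C)CC(Br)=C)[C@H](O1)[C@H]2O[C@]2(C)CCC=O | intermediate
36 | C10 alkenyl-CrCl2 species (not isolated) | O=C1C(COC(C)=O)=C([C@@H](OC(=O)/C(C)=C/C)CC(=C)[Cr](Cl)Cl)[C@H](O1)[C@H]2O[C@]2(C)CCC=O | intermediate
37 | (4R,5R,6S,8S)-13-acetoxy-4,5-epoxy-1-hydroxy-8-tigloyloxygermacra-7(11),10(14)-dien-12,6-olide, C1 epimers | C=C1C[C@H](OC(=O)/C(C)=C/C)C2=C(COC(C)=O)C(=O)O[C@@H]2[C@H]2O[C@]2(C)CCC1O | intermediate
38 | (4R,5R,6S,8S)-13-acetoxy-4,5-epoxy-1-oxo-8-tigloyloxygermacra-7(11),10(14)-dien-12,6-olide (CNP0225286.1) | C=C1C[C@H](OC(=O)/C(C)=C/C)C2=C(COC(C)=O)C(=O)O[C@@H]2[C@H]2O[C@]2(C)CCC1=O | target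

## Step count and risks
Total steps: 21. Longest linear sequence: 19 (steps 1, 2, 4–15, 17–21, from geraniol).

**Step 20, ten-membered ring closure.** This is the riskiest step. The ring is strained, a vinylic bromide reacts more slowly than an iodide, and the chromium alkoxide sits across the ring from the epoxide.

The fallback sets out from 25 and comes back at 37. It replaces the halide/aldehyde closure by a reductive alkyne/aldehyde closure.
- The (S,S)-bromoborane of step 17 is loaded with triphenyl(prop-2-ynyl)stannane. The resulting allenylborane adds to 25 to give the (8S)-homopropargylic alcohol F1.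
- Tigloyl chloride 32 in pyridine gives the alkynyl tiglate F2.
- Ozonolysis of the prenyl alkene as in step 19 gives the ynal F3.
- Ni(cod)2 with 1,3-bis(2,6-diisopropylphenyl)imidazol-2-ylidene and Et3SiH, with slow addition in THF, closes C1–C10. The bulky carbene favours the exo-methylene regiochemistry and gives the macrocyclic triethylsilyl ether F4.
- HF·pyridine then gives 37.
- The C13 allylic acetate is the group to watch, because zerovalent nickel can ionise it.

**Step 17, asymmetric 2-bromoallylation.** The enal is hindered and sensitive, and the level and sense of induction are uncertain because C6 may also exert an influence.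

The fallback sets out from 25 and comes back at 33. It gives up reagent control in favour of stereoconvergence.
- Indium powder and 26 in THF/H2O (Barbier allylation) give 31 together with its C8 epimer, the (8R)-alcohol F5.
- The two are diastereomers and are separated on silica.
- 31 is acylated as in step 18.
- F5 is esterified with tiglic acid, PPh3 and diisopropyl azodicarboxylate (Mitsunobu, inversion at C8).
- Both epimers therefore end as 33.

**Step 13, selenoxide elimination.** It needs selenium cis to H-7, and it could eliminate toward C13 instead.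

The fallback sets out from 18 and comes back at 23. It needs no syn-hydrogen.
- DDQ in dioxane at rt dehydrogenates the hydroxymethylene lactone by hydride abstraction at C7 and gives the α-formylbutenolide F6.
- F6 is reduced at once with NaBH4/CeCl3·7H2O in MeOH at −78 °C to the α-(hydroxymethyl)butenolide F7.
- Ac2O/pyridine then gives 23.

## Further compounds
F1 | step 20 | {(5S)-4-[(1S)-1-hydroxybut-3-ynyl]-5-[(2R,3R)-3-methyl-3-(4-methylpent-3-enyl)oxiran-2-yl]-2-oxo-2,5-dihydrofuran-3-yl}methyl acetate | O=C1C(COC(C)=O)=C([C@@H](O)CC#C)[C@H](O1)[C@H]2O[C@]2(C)CCC=C(C)C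
F2 | step 20 | (8S)-tiglate of F1 | O=C1C(COC(C)=O)=C([C@@H](OC(=O)/C(C)=C/C)CC#C)[C@H](O1)[C@H]2O[C@]2(C)CCC=C(C)C
F3 | step 20 | C1 aldehyde of F2 (ynal) | O=C1C(COC(C)=O)=C([C@@H](OC(=O)/C(C)=C/C)CC#C)[C@H](O1)[C@H]2O[C@]2(C)CCC=O
F4 | step 20 | C1 triethylsilyl ether of 37, C1 epimers | C=C1C[C@H](OC(=O)/C(C)=C/C)C2=C(COC(C)=O)C(=O)O[C@@H]2[C@H]2O[C@]2(C)CCC1O[Si](CC)(CC)CC
F5 | step 17 | (8R)-epimer of 31 | O=C1C(COC(C)=O)=C([C@H](O)CC(Br)=C)[C@H](O1)[C@H]2O[C@]2(C)CCC=C(C)C
F6 | step 13 | (5S)-4-[(TBS-oxy)methyl]-5-[(2R,3R)-3-methyl-3-(4-methylpent-3-enyl)oxiran-2-yl]-2-oxo-2,5-dihydrofuran-3-carbaldehyde | O=C1C(C=O)=C(CO[Si](C)(C)C(C)(C)C)[C@H](O1)[C@H]2O[C@]2(C)CCC=C(C)C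
F7 | step 13 | 3-(hydroxymethyl) analogue of F6 | O=C1C(CO)=C(CO[Si](C)(C)C(C)(C)C)[C@H](O1)[C@H]2O[C@]2(C)CCC=C(C)C
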